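**Strategy.** Everything rests on disconnecting C6–C10 and C1–C2 of the cis-fused cyclopentane–cycloheptane core. The exocyclic C1=CH2 beside ring-fusion carbon C10 is read as the surviving half of an allene, C10=C1=CH2. Its internal double bond and a 1-siloxy-1-vinylcyclopropane (C6=C5, C4, C3, C2), joined through C7–C9, combine in one rhodium-catalysed (5+2) cycloaddition. This closes both rings, sets C6 and C10 cis, and leaves a C4 silyl enol ether marking C5 for gem-dimethylation. The precursor is an acyclic allene–vinylcyclopropane whose C9 quaternary centre (methyl, CH2OSi(i-Pr)3) comes from geraniol by asymmetric epoxidation and a 1,2-shift. The lactone side chain is grown afterwards from C11.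

Key step: step 10

Remark: locants C1–C16 are those of the target skeleton (C1 bears =CH2, C5 is CMe2, C6/C10 are the ring-fusion carbons, C9 is the quaternary centre, C11–C16 form the side chain); reagents that supply only heteroatoms or protecting groups are given by name and SMILES in the step and carry no number.

Step 1
Reactants: 1 geraniol
Product: 2 (2S,3S)-2,3-epoxygeraniol
Conditions: Ti(OiPr)4 (5 mol%), L-(+)-diethyl tartrate (7 mol%), t-BuOOH, 4 Å molecular sieves, CH2Cl2, −20 °C
Reagents that add atoms: tert-butyl hydroperoxide, CC(C)(C)OO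
Why: Sharpless asymmetric epoxidation of the allylic alcohol, where the natural tartrate should give the (2S,3S) epoxide and so fix the carbon that becomes C9.

Step 2
Reactants: 2 (2S,3S)-2,3-epoxygeraniol
Product: 3 triisopropylsilyl ether of 2
Conditions: i-Pr3SiCl, imidazole, DMAP (cat.), CH2Cl2, rt
Reagents that add atoms: chlorotri(propan-2-yl)silane, CC(C)[Si](Cl)(C(C)C)C(C)C
Why: Standard silylation of a primary alcohol; the bulky, weakly coordinating silyl ether is what both the next rearrangement and the later cycloaddition require.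

Step 3
Reactants: 3 triisopropylsilyl ether of 2
Product: 4 (2S)-2,6-dimethyl-2-{[tri(propan-2-yl)silyl]oxymethyl}hept-5-enal
Conditions: MeAl(OC6H2-4-Br-2,6-t-Bu2)2 [methylaluminium bis(4-bromo-2,6-di-tert-butylphenoxide), 20 mol%], CH2Cl2, −78 to −20 °C
Reagents that add atoms: none
Why: Lewis-acid-promoted semipinacol-type rearrangement of a 2,3-epoxy silyl ether, in which the epoxide ionises at its tertiary carbon and the silyloxymethyl group migrates anti to the breaking C–O bond, so the epoxide chirality is transferred with inversion to the all-carbon quaternary centre (future C9) and the former C2 becomes the aldehyde.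

Step 4
Reactants: 4 (2S)-aldehyde; 5 dimethyl (1-diazo-2-oxopropyl)phosphonate
Product: 6 (3R)-3,7-dimethyl-3-{[tri(propan-2-yl)silyl]oxymethyl}oct-6-en-1-yne
Conditions: K2CO3, MeOH, 0 °C to rt
Reagents that add atoms: 5 dimethyl (1-diazo-2-oxopropyl)phosphonate, COP(=O)(OC)C(=[N+]=[N-])C(C)=O
Why: Ohira–Bestmann alkyne homologation, safe here because the aldehyde has no α-hydrogen and so cannot epimerise or eliminate in basic methanol.

Step 5
Reactants: 6 (3R)-enyne
Product: 7 (4R)-4-methyl-4-{[tri(propan-2-yl)silyl]oxymethyl}hex-5-ynal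
Conditions: O3, CH2Cl2/MeOH, pyridine, −78 °C (Sudan Red 7B end point); then Me2S
Reagents that add atoms: ozone, [O-][O+]=O
Why: Ozonolysis with reductive work-up, chemoselective because the trisubstituted alkene reacts far faster than the terminal alkyne and the dye marks the end point.

Step 6
Reactants: 7 alkynyl aldehyde; 8 triethyl phosphonoacetate
Product: 9 ethyl (2E,6R)-6-methyl-6-{[tri(propan-2-yl)silyl]oxymethyl}oct-2-en-7-ynoate
Conditions: LiCl, DBU, MeCN, rt
Reagents that add atoms: 8 triethyl phosphonoacetate, CCOC(=O)CP(=O)(OCC)OCC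
Why: Horner–Wadsworth–Emmons olefination under mild amine/LiCl conditions should give the E-enoate without deprotonating the alkyne.

Step 7
Reactants: 9 (E)-enoate; 10 ethylmagnesium bromide
Product: 11 1-[(1E,5R)-5-methyl-5-{[tri(propan-2-yl)silyl]oxymethyl}hept-1-en-6-yn-1-yl]cyclopropan-1-ol
Conditions: EtMgBr (4 equiv), Ti(OiPr)4 (0.5 equiv), THF, 0 °C to rt; aq. NH4Cl at 0 °C
Reagents that add atoms: 10 ethylmagnesium bromide, CC[Mg]Br
Why: Kulinkovich cyclopropanation, in which the titanacyclopropane from EtMgBr adds twice to the ester carbonyl; the first equivalent of Grignard reagent masks the alkyne as its magnesium acetylide and the β-substituted E-alkene is retained.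

Step 8
Reactants: 11 alkenylcyclopropanol
Product: 12 tert-butyldimethylsilyl ether of 11
Conditions: t-BuMe2SiOTf, 2,6-lutidine, CH2Cl2, −78 to 0 °C
Reagents that add atoms: tert-butyldimethylsilyl triflate, CC(C)(C)[Si](C)(C)OS(=O)(=O)C(F)(F)F
Why: Silylation of the tertiary cyclopropanol with a silyl triflate and a hindered base avoids the acid- or base-induced ring opening of the cyclopropanol.

Step 9
Reactants: 12 alkynyl siloxyvinylcyclopropane; 13 formaldehyde (as paraformaldehyde)
Product: 15 allene-tethered 1-siloxy-1-vinylcyclopropane (9R), via propargylic amine 14 (not isolated)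
Conditions: (CH2O)n, CuBr (0.5 equiv), i-Pr2NH, 1,4-dioxane, reflux
Reagents that add atoms: 13 formaldehyde, C=O
Why: Crabbé allene homologation, a Mannich reaction to the propargylic amine followed by copper-mediated internal hydride transfer and loss of the imine, turns the terminal alkyne into the terminal allene C10=C1=CH2.

Step 10
Reactants: 15 allene-tethered 1-siloxy-1-vinylcyclopropane
Product: 16 cis-fused cycloadduct (6R,9R,10S) with C1 methylidene and C4 silyl enol ether
Conditions: [Rh(CO)2Cl]2 (5 mol%), toluene (degassed, 0.02 M), 90 °C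
Reagents that add atoms: none
Why: Monovalent rhodium binds the vinylcyclopropane and the internal C10=C1 bond of the allene, oxidative coupling with cleavage of one C4–CH2 cyclopropane bond gives a trivalent rhodium allyl metallacycle containing the new C6–C10 bond, and C–C reductive elimination then joins C1 to C2. The closest known reaction type is the intramolecular (5+2) cycloaddition of vinylcyclopropanes with tethered allenes under [Rh(CO)2Cl]2, which is also known for 1-oxygenated cyclopropanes. The cyclopentane closes when C6–C10 forms across the three-atom C7–C9 tether, and the cycloheptane closes in the reductive elimination from the eight-membered rhodacycle. C6 and C10 are created together and cis, because both partners add suprafacially, and their sense relative to C9 is set by the quaternary centre, whose bulky silyloxymethyl group should take the convex face of the forming bicycle while the methyl group lies on the side of C1. The step needs chemoselectivity for the internal allene bond (secured by the short tether, the distal bond surviving as C1=CH2) and facial selectivity (resting on the size difference between CH3 and CH2OSi(i-Pr)3); the two cyclopropane CH2 groups are equivalent, so ring opening has no regiochemical issue, and the siloxy group ends as the C4 enol ether.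

Step 11
Reactants: 16 cycloadduct; 17 N,N-dimethylmethyleneiminium iodide; 18 iodomethane
Product: 21 C5-methylidene C4-ketone, via Mannich base 19 (not isolated), via ammonium iodide 20 (not isolated)
Conditions: Me2N=CH2+ I−, CH2Cl2, 0 °C to rt; then MeI, THF, rt; then DBU, 0 °C
Reagents that add atoms: 17 N,N-dimethylmethyleneiminium iodide, C=[N+](C)C.[I-]
Why: Mannich reaction of the silyl enol ether places the aminomethyl group regiospecifically at C5, and quaternisation followed by base-induced elimination gives the α-methylene ketone.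

Step 12
Reactants: 21 α-methylene ketone; 18 iodomethane
Product: 23 C5,C5-dimethyl C4-ketone, via lithium enolate 22 (not isolated)
Conditions: LiBH(s-Bu)3, THF, −78 °C; then MeI (5 equiv), DMPU, −78 to 0 °C
Reagents that add atoms: 18 iodomethane, CI
Why: Reductive alkylation of an enone: conjugate hydride addition to the β-unsubstituted enone makes the first methyl group and the C5 enolate regiospecifically, and C-methylation of that enolate completes the gem-dimethyl group without touching C3.

Step 13
Reactants: 23 gem-dimethyl ketone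
Product: 24 C11 hydroxy ketone
Conditions: Bu4NF, THF, rt
Reagents that add atoms: none
Why: Fluoride-mediated cleavage of the silyl ether frees the C11 alcohol before the strongly basic reduction.

Step 14
Reactants: 24 hydroxy ketone
Product: 26 C11 alcohol of the deoxygenated bicycle, via hydrazone 25 (not isolated)
Conditions: N2H4·H2O, KOH, diethylene glycol, 130 °C then 200 °C, argon
Reagents that add atoms: none
Why: Wolff–Kishner reduction (Huang-Minlon procedure) removes the C4 carbonyl, which has no epimerisable neighbour (C5 is quaternary), while the isolated alkene is inert to base and exclusion of air prevents diimide formation.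

Step 15
Reactants: 26 C11 alcohol
Product: 27 C11 aldehyde
Conditions: Dess–Martin periodinane, CH2Cl2, 0 °C to rt
Reagents that add atoms: none
Why: Dess–Martin oxidation of the neopentyl primary alcohol gives an aldehyde that cannot enolise.

Step 16
Reactants: 27 C11 aldehyde; 28 (methoxymethyl)triphenylphosphonium chloride
Product: 30 homologated aldehyde C9–C11H2–C13HO, via enol ether 29 (not isolated)
Conditions: 28, KN(SiMe3)2, THF, 0 °C to rt; then 1 M HCl, THF, 0 °C to rt
Reagents that add atoms: 28 (methoxymethyl)triphenylphosphonium chloride, COC[P+](c1ccccc1)(c1ccccc1)c1ccccc1.[Cl-]; water, O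
Why: Wittig methoxymethylenation followed by mild hydrolysis of the enol ether is a one-carbon aldehyde homologation, which turns C11 into an enolisable CH2 and adds C13.

Step 17
Reactants: 30 homologated aldehyde; 13 formaldehyde (37% aqueous)
Product: 31 (11R)-β-hydroxy aldehyde C9–C11H(C12H2OH)–C13HO
Conditions: aq. CH2O, (S)-2-[diphenyl(trimethylsilyloxy)methyl]pyrrolidine (20 mol%), pH 7 phosphate buffer, toluene, rt
Reagents that add atoms: 13 formaldehyde, C=O
Why: Enamine-catalysed cross-aldol reaction (α-hydroxymethylation), in which the diaryl(silyloxy)methyl group of the (S)-catalyst shields one face of the E-enamine so that formaldehyde should add to the other face and give the 11R centre under catalyst control.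

Step 18
Reactants: 31 β-hydroxy aldehyde; 32 (triphenylphosphoranylidene)ketene
Product: 34 α,β-unsaturated δ-lactone (O–C12, C15=O, C16=C13, C11 in the ring), via acyl ylide 33 (not isolated)
Conditions: Ph3P=C=C=O, toluene, 70 °C
Reagents that add atoms: 32 (triphenylphosphoranylidene)ketene, O=C=C=P(c1ccccc1)(c1ccccc1)c1ccccc1
Why: The alcohol adds to the cumulated ylide to give an ester-stabilised ylide, and an intramolecular Wittig reaction with the aldehyde closes the six-membered unsaturated lactone, Z by ring constraint, under neutral conditions that spare the C11 centre.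

Step 19
Reactants: 34 unsaturated δ-lactone; 35 (chloromethyl)(isopropoxy)dimethylsilane (as its Grignard reagent)
Product: 36 trans-4,5-disubstituted δ-lactone with C14H2SiMe2(Oi-Pr) at C13
Conditions: (i-PrO)Me2SiCH2MgCl (from 35, Mg, THF), CuI (10 mol%), THF, −78 to −30 °C; aq. NH4Cl
Reagents that add atoms: (isopropoxydimethylsilyl)methylmagnesium chloride from 35, CC(C)O[Si](C)(C)C[Mg]Cl
Why: Copper-catalysed conjugate addition of a hydroxymethyl anion equivalent, which should enter C13 anti to the bulky substituent on the neighbouring ring carbon C11 and so set C13 by ring control.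

Step 20
Reactants: 36 silylmethyl δ-lactone
Product: 38 hydroxy γ-lactone (O–C14, C15=O) with free C12H2OH, via hydroxymethyl lactone 37 (not isolated)
Conditions: KF, KHCO3, 30% H2O2, THF/MeOH, rt; then DBU (cat.), CH2Cl2, rt
Reagents that add atoms: hydrogen peroxide, OO
Why: Tamao oxidation converts the C–Si bond into C14–OH under nucleophilic peroxide conditions that leave the alkene alone, and base-catalysed translactonisation should then move the acyl group to the new hydroxyl to give the more stable five-membered lactone.

Step 21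
Reactants: 38 hydroxy γ-lactone
Product: 39 triethylsilyl ether of 38
Conditions: Et3SiCl, imidazole, CH2Cl2, 0 °C
Reagents that add atoms: chlorotriethylsilane, CC[Si](Cl)(CC)CC
Why: Silylation blocks the C12 hydroxyl so that no alkoxide can reopen or isomerise the lactone during enolate formation.

Step 22
Reactants: 39 silylated γ-lactone
Product: 41 C12,C16-diol (trans-α-hydroxy-β-substituted γ-lactone), via silyl ether 40 (not isolated)
Conditions: KN(SiMe3)2, THF, −78 °C; 2-(phenylsulfonyl)-3-phenyloxaziridine, −78 °C; AcOH; then PPTS, MeOH, rt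
Reagents that add atoms: 2-(phenylsulfonyl)-3-phenyloxaziridine, O=S(=O)(c1ccccc1)N1OC1c1ccccc1
Why: Enolate hydroxylation with a Davis oxaziridine, where the oxidant should approach the potassium enolate anti to the C13 substituent to give the trans C16 alcohol, and the mildly acidic methanol work-up removes the triethylsilyl group.

Step 23
Reactants: 41 diol; 42 acetic anhydride
Product: 43 target diacetate
Conditions: Ac2O, pyridine, DMAP (cat.), CH2Cl2, 0 °C to rt
Reagents that add atoms: 42 acetic anhydride, CC(=O)OC(C)=O
Why: Acylation of the primary C12 and secondary C16 alcohols under mild nucleophilic catalysis completes the target without touching any stereocentre.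

**Compound list**

1 | geraniol, (2E)-3,7-dimethylocta-2,6-dien-1-ol | CC(C)=CCC/C(C)=C/CO | starting material
2 | (2S,3S)-2,3-epoxygeraniol | OC[C@@H]1O[C@@]1(C)CCC=C(C)C | intermediate
3 | (2S,3S)-2,3-epoxygeranyl triisopropylsilyl ether | CC(C)[Si](C(C)C)(C(C)C)OC[C@@H]1O[C@@]1(C)CCC=C(C)C | intermediate
4 | (2S)-2,6-dimethyl-2-{[tri(propan-2-yl)silyl]oxymethyl}hept-5-enal | O=C[C@](C)(CO[Si](C(C)C)(C(C)C)C(C)C)CCC=C(C)C | intermediate
5 | dimethyl (1-diazo-2-oxopropyl)phosphonate | COP(=O)(OC)C(=[N+]=[N-])C(C)=O | starting material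
6 | (3R)-3,7-dimethyl-3-{[tri(propan-2-yl)silyl]oxymethyl}oct-6-en-1-yne | C#C[C@](C)(CO[Si](C(C)C)(C(C)C)C(C)C)CCC=C(C)C | intermediate
7 | (4R)-4-methyl-4-{[tri(propan-2-yl)silyl]oxymethyl}hex-5-ynal | C#C[C@](C)(CO[Si](C(C)C)(C(C)C)C(C)C)CCC=O | intermediate
8 | triethyl phosphonoacetate | CCOC(=O)CP(=O)(OCC)OCC | starting material
9 | ethyl (2E,6R)-6-methyl-6-{[tri(propan-2-yl)silyl]oxymethyl}oct-2-en-7-ynoate | C#C[C@](C)(CO[Si](C(C)C)(C(C)C)C(C)C)CC/C=C/C(=O)OCC | intermediate
10 | ethylmagnesium bromide | CC[Mg]Br | starting material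
11 | 1-[(1E,5R)-5-methyl-5-{[tri(propan-2-yl)silyl]oxymethyl}hept-1-en-6-yn-1-yl]cyclopropan-1-ol | C#C[C@](C)(CO[Si](C(C)C)(C(C)C)C(C)C)CC/C=C/C1(O)CC1 | intermediate
12 | tert-butyldimethylsilyl ether of 11 | C#C[C@](C)(CO[Si](C(C)C)(C(C)C)C(C)C)CC/C=C/C1(O[Si](C)(C)C(C)(C)C)CC1 | intermediate
13 | formaldehyde (used as paraformaldehyde and as 37% aqueous solution) | C=O | starting material
14 | propargylic diisopropylamine from 12 (alkyne terminus carrying CH2N(i-Pr)2) | CC(C)N(C(C)C)CC#C[C@](C)(CO[Si](C(C)C)(C(C)C)C(C)C)CC/C=C/C1(O[Si](C)(C)C(C)(C)C)CC1 | intermediate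
15 | allene-tethered 1-siloxy-1-vinylcyclopropane, (9R), E-alkene, C9 bearing CH3 and CH2OSi(i-Pr)3 | C=C=C[C@](C)(CO[Si](C(C)C)(C(C)C)C(C)C)CC/C=C/C1(O[Si](C)(C)C(C)(C)C)CC1 | intermediate
16 | cis-fused cycloadduct (6R,9R,10S): bicyclo[5.3.0]decane core, C1 methylidene, C4=C5 tert-butyldimethylsilyl enol ether, H6, H10 and CH2OSi(i-Pr)3 on one face | C=C1CCC(O[Si](C)(C)C(C)(C)C)=C[C@@H]2CC[C@@](C)(CO[Si](C(C)C)(C(C)C)C(C)C)[C@H]12 | intermediate
17 | N,N-dimethylmethyleneiminium iodide | C=[N+](C)C.[I-] | starting material
18 | iodomethane | CI | starting material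
19 | Mannich base: C4 ketone with CH2NMe2 at C5 (C5 epimers) | C=C1CCC(=O)C(CN(C)C)[C@@H]2CC[C@@](C)(CO[Si](C(C)C)(C(C)C)C(C)C)[C@H]12 | intermediate
20 | trimethylammonium iodide of 19 | C=C1CCC(=O)C(C[N+](C)(C)C)[C@@H]2CC[C@@](C)(CO[Si](C(C)C)(C(C)C)C(C)C)[C@H]12.[I-] | intermediate
21 | C4 ketone with C5 methylidene (ring centres as in 16) | C=C1CCC(=O)C(=C)[C@@H]2CC[C@@](C)(CO[Si](C(C)C)(C(C)C)C(C)C)[C@H]12 | intermediate
22 | lithium C4=C5 enolate carrying one C5 methyl | C=C1CCC([O-])=C(C)[C@@H]2CC[C@@](C)(CO[Si](C(C)C)(C(C)C)C(C)C)[C@H]12.[Li+] | intermediate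
23 | C5,C5-dimethyl C4 ketone, C11 silyl ether | C=C1CCC(=O)C(C)(C)[C@@H]2CC[C@@](C)(CO[Si](C(C)C)(C(C)C)C(C)C)[C@H]12 | intermediate
24 | C5,C5-dimethyl C4 ketone with free C11H2OH | C=C1CCC(=O)C(C)(C)[C@@H]2CC[C@@](C)(CO)[C@H]12 | intermediate
25 | C4 hydrazone of 24 | C=C1CCC(=NN)C(C)(C)[C@@H]2CC[C@@](C)(CO)[C@H]12 | intermediate
26 | C11 alcohol: cis-fused core (C1=CH2, C5 gem-dimethyl, C9 methyl) with CH2OH on C9 | C=C1CCCC(C)(C)[C@@H]2CC[C@@](C)(CO)[C@H]12 | intermediate
27 | C11 aldehyde (CHO on C9) | C=C1CCCC(C)(C)[C@@H]2CC[C@@](C)(C=O)[C@H]12 | intermediate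
28 | (methoxymethyl)triphenylphosphonium chloride | COC[P+](c1ccccc1)(c1ccccc1)c1ccccc1.[Cl-] | starting material
29 | methyl enol ether C9–CH=CH–OMe (E/Z mixture) | C=C1CCCC(C)(C)[C@@H]2CC[C@@](C)(C=COC)[C@H]12 | intermediate
30 | homologated aldehyde C9–C11H2–C13HO | C=C1CCCC(C)(C)[C@@H]2CC[C@@](C)(CC=O)[C@H]12 | intermediate
31 | (11R)-β-hydroxy aldehyde C9–C11H(CH2OH)–CHO | C=C1CCCC(C)(C)[C@@H]2CC[C@@](C)([C@H](CO)C=O)[C@H]12 | intermediate
32 | (triphenylphosphoranylidene)ketene | O=C=C=P(c1ccccc1)(c1ccccc1)c1ccccc1 | starting material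
33 | ester-stabilised ylide: C12–O–C(=O)–CH=PPh3 with the C13 aldehyde still free | C=C1CCCC(C)(C)[C@@H]2CC[C@@](C)([C@H](COC(=O)C=P(c3ccccc3)(c3ccccc3)c3ccccc3)C=O)[C@H]12 | intermediate
34 | (5R)-5-substituted 5,6-dihydro-2H-pyran-2-one, ring position 5 being C11 and carrying the bicyclic C9 substituent | C=C1CCCC(C)(C)[C@@H]2CC[C@@](C)([C@@H]3COC(=O)C=C3)[C@H]12 | intermediate
35 | (chloromethyl)(isopropoxy)dimethylsilane | CC(C)O[Si](C)(C)CCl | starting material
36 | trans-4,5-disubstituted tetrahydropyran-2-one: CH2SiMe2(Oi-Pr) on C13 trans to the bicyclic group on C11 | C=C1CCCC(C)(C)[C@@H]2CC[C@@](C)([C@@H]3COC(=O)C[C@H]3C[Si](C)(C)OC(C)C)[C@H]12 | intermediate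
37 | trans-4-(hydroxymethyl) δ-lactone | C=C1CCCC(C)(C)[C@@H]2CC[C@@](C)([C@@H]3COC(=O)C[C@H]3CO)[C@H]12 | intermediate
38 | β-substituted γ-butyrolactone (O–C14, C15=O) with free C12H2OH; C11 and C13 as in the target | C=C1CCCC(C)(C)[C@@H]2CC[C@@](C)([C@H](CO)[C@@H]3COC(=O)C3)[C@H]12 | intermediate
39 | C12 triethylsilyl ether of 38 | C=C1CCCC(C)(C)[C@@H]2CC[C@@](C)([C@H](CO[Si](CC)(CC)CC)[C@@H]3COC(=O)C3)[C@H]12 | intermediate
40 | C12 triethylsilyl ether of the trans-C16-hydroxy lactone | C=C1CCCC(C)(C)[C@@H]2CC[C@@](C)([C@H](CO[Si](CC)(CC)CC)[C@@H]3COC(=O)[C@H]3O)[C@H]12 | intermediate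
41 | C12,C16-diol (trans-α-hydroxy-β-substituted γ-lactone) | C=C1CCCC(C)(C)[C@@H]2CC[C@@](C)([C@H](CO)[C@@H]3COC(=O)[C@H]3O)[C@H]12 | intermediate
42 | acetic anhydride | CC(=O)OC(C)=O | starting material
43 | CNP0234964.1, the C12,C16-diacetate (6R,9R,10S,11R,13R,16S) | C=C1CCCC(C)(C)[C@@H]2CC[C@@](C)([C@H](COC(C)=O)[C@@H]3COC(=O)[C@H]3OC(C)=O)[C@H]12 | target

**Totals.** Total step count: 23. Longest linear sequence: 23 steps (from geraniol; the route is fully linear).

**Steps most likely to fail**

1. Step 10. The ring-forming event may discriminate poorly between the methyl and silyloxymethyl groups on C9, so that C6/C10 form on both faces, or the terminal allene may be lost to oligomerisation before it cycloadds. The fallback replaces the allene by an alkyne and makes the exocyclic alkene afterwards. It sets out from 12: the lithium acetylide (n-BuLi, THF, −78 °C) is alkylated with Me3SiCH2OTf to give propargylsilane F1. The alkyne–vinylcyclopropane (5+2) cycloaddition under [Rh(CO)2Cl]2 then gives bicyclic diene F2 (C1=C10, C1 carrying CH2SiMe3, C4 enol ether), in which only C6 is a new stereocentre. The operations of steps 11 and 12 (with NaHCO3 in place of DBU for the elimination) give enone F3 and gem-dimethyl ketone F4. Protodesilylation of the allylsilane (CF3CO2H, CH2Cl2, −40 °C) puts hydrogen on C10 from the face of H6 and shifts the double bond to C1=CH2, which comes back to the route at 23.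

2. Step 17. The catalyst and the neighbouring C9 centre may be mismatched, which would lower the selectivity at C11, or the aldol product may dehydrate to the α-methylene aldehyde. The fallback sets C11 by an auxiliary-controlled alkylation and sets out from 30. Condensation with (R)-1-amino-2-(methoxymethyl)pyrrolidine gives RAMP hydrazone F5; this auxiliary antipode is chosen because it should deliver the electrophile to the face that gives 11R. Deprotonation (LiN(i-Pr)2, THF, −78 °C) and alkylation with 4-MeOC6H4CH2OCH2Cl gives alkylated hydrazone F6. Cleavage with aqueous oxalic acid/Et2O gives protected hydroxy aldehyde F7. Z-selective olefination ((CF3CH2O)2P(O)CH2CO2Me, KN(SiMe3)2, 18-crown-6, THF, −78 °C) gives (Z)-enoate F8. Removal of the 4-methoxybenzyl group with DDQ (CH2Cl2/H2O) and acid-catalysed lactonisation (camphorsulfonic acid, CH2Cl2) come back to the route at 34.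

3. Step 19. The organomagnesium reagent may attack the lactone carbonyl and open the ring, or the organocopper species may fail to reach C13 next to the bulky C11 substituent. The fallback is a radical hydroxymethylation and sets out from 34: irradiation (350 nm) in degassed methanol with benzophenone generates the nucleophilic hydroxymethyl radical, which should add to C13 anti to the C11 substituent and give 37 directly. This is then equilibrated with DBU as in step 20 and comes back to the route at 38; the fallback makes no compound outside the list.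

**Further compounds**

F1 | step 10 | propargylsilane: 12 with the alkyne terminus carrying CH2SiMe3 | C[Si](C)(C)CC#C[C@](C)(CO[Si](C(C)C)(C(C)C)C(C)C)CC/C=C/C1(O[Si](C)(C)C(C)(C)C)CC1
F2 | step 10 | bicyclic diene: C1(CH2SiMe3)=C10, C4=C5 tert-butyldimethylsilyl enol ether, C6 and C9 as in 16 | C[Si](C)(C)CC1=C2[C@H](C=C(O[Si](C)(C)C(C)(C)C)CC1)CC[C@@]2(C)CO[Si](C(C)C)(C(C)C)C(C)C
F3 | step 10 | C5-methylidene C4-ketone of the allylsilane series | C[Si](C)(C)CC1=C2[C@H](C(=C)C(=O)CC1)CC[C@@]2(C)CO[Si](C(C)C)(C(C)C)C(C)C
F4 | step 10 | C5,C5-dimethyl C4-ketone of the allylsilane series | C[Si](C)(C)CC1=C2[C@H](C(C)(C)C(=O)CC1)CC[C@@]2(C)CO[Si](C(C)C)(C(C)C)C(C)C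
F5 | step 17 | RAMP hydrazone of 30 | C=C1CCCC(C)(C)[C@@H]2CC[C@@](C)(C/C=N/N3CCC[C@@H]3COC)[C@H]12
F6 | step 17 | (11S)-alkylated RAMP hydrazone carrying CH2OCH2C6H4OMe-4 at C11 | C=C1CCCC(C)(C)[C@@H]2CC[C@@](C)([C@H](COCc3ccc(OC)cc3)/C=N/N3CCC[C@@H]3COC)[C@H]12
F7 | step 17 | 4-methoxybenzyl ether of 31 | C=C1CCCC(C)(C)[C@@H]2CC[C@@](C)([C@H](COCc3ccc(OC)cc3)C=O)[C@H]12
F8 | step 17 | methyl (Z)-enoate C13=C16–C15O2Me with the C12 4-methoxybenzyl ether | C=C1CCCC(C)(C)[C@@H]2CC[C@@](C)([C@H](COCc3ccc(OC)cc3)/C=C\C(=O)OC)[C@H]12
F0 | step 19 | none | none
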